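**The fork.** Follow one molecule charged as J or D and ask its chance of standing as G at a given time. If each step takes one molecule at a time, that chance carries no concentration, and a small run speaks for a larger one.

| flask | J | D | remark | time |
|---|---|---|---|---|
| alder | 0.20 M | 0.10 equiv | run made earlier |  |
| maple | 0.30 M | 0.10 equiv | run made earlier |  |
| flask | 0.40 M | 0.100 equiv |  | 15 d |

| run | time / d | G / % | J / % |
|---|---|---|---|
| alder | 0.333 | 14.1 | 56.5 |
| alder | 0.625 | 17.4 | 36.5 |
| alder | 1.25 | 18.4 | 14.7 |
| alder | 2.50 | 18.1 | 2.8 |
| alder | 5.00 | 14.6 | 0.1 |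
| alder | 10.0 | 11.9 | 0 |
| maple | 0.333 | 13.2 | 56.1 |
| maple | 0.625 | 16.6 | 36.2 |
| maple | 1.25 | 18.7 | 14.9 |
| maple | 2.50 | 18.2 | 1.7 |
| maple | 5.00 | 14.6 | 0 |
| maple | 10.0 | 11.3 | 0 |

(standard deviation of a reading: 0.3 percentage points)

- the best time, 15 d at the latest, for G
- the amount of G, in percent of the J and D together charged, at that time

- the numbers in the tables scatter by 0.3 percentage points (one standard deviation)

**The share.** At 1.25 d the two runs together give 21.8% for the G share, a selectivity: G divided by the part of the charge no longer J. Alder alone reads 21.6% and maple 22.0%.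

**First doubt.** Early on, alder stands above maple by 0.9 percentage points at 0.333 d, against a scatter of 0.3 points per reading, so a step taking two molecules might be at work. But at 1.25 d maple is the higher by 0.3 points, and at 2.50 d the gap is smaller than the scatter. So the 0.40 M flask is reckoned on the same curve near its top.

**Second doubt.** The reading at 1.25 d need not be the top. G averages 18.6% there and less at 2.50 d, 18.1%. Over the same doubling of time, the rise into 1.25 d is 1.6 points and the fall out of it 0.4 points, so the rise is larger. This reckoning therefore puts the top between 1.25 d and 2.50 d, a little above the first average.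

**The forecast.** It gives 18.6% at 1.6 d, holding that “the overall kinetics appear concentration-independent”.

**The result.** The flask tops at 18.8% at 1.47 d, with 10.6% of the charge left as J, where the G share gives 19.5%, more than the flask's top.

    J ⇌ D (K = 0.201, k = 0.0312 h⁻¹)
    J → G (k = 0.0392 h⁻¹)
    D → Z (k = 0.436 h⁻¹)
    G ⇌ Z (K = 6.76, k = 0.0196 h⁻¹)
    G ⇌ E (K = 1.42, k = 0.155 h⁻¹)
    2 D → L (k = 0.757 M⁻¹ h⁻¹)

**The neighbour.** A neighbouring flask charges 0.0400 equiv of D instead. At the same fraction of its own J left, it holds 11.2% J, and the share gives 19.4% G; its simulated best is 19.4%.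

The earlier runs and the new flask come from a simulation from invented constants, noise included.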